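**Retrosynthetic overview**
- The strategy rests on ring A carrying three contiguous oxygenated or carboxylated carbons: C6–OAr (to ring B), C1–CO2H and C2–OMe. This is the pattern left when a nucleophile and an electrophile add across the C1≡C6 bond of a 3-methoxyaryne.
- The O–C6 and C1–CO2H bonds are cut together. This gives a ring A 1-silyl-6-triflate with the diol masked as an acetonide, the ring B phenoxide and CO2.
- Ring A comes from 4-hydroxy-2-methoxybenzaldehyde by O-carbamate formation, Brown methallylboration (sets the R carbinol), Markovnikov hydration, acetonide formation, silylation at C1 between OMe and the carbamate, then carbamate to phenol to triflate.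
- Ring B comes from 3-hydroxy-5-methylbenzoic acid by reduction, protection of both hydroxyls as MOM ethers, then lithiation between the two acetal arms and borylation/oxidation. The central OH enters last, so no hydroxyl differentiation is needed.
- Both benzene rings are bought. The only ring formed is the temporary 1,3-dioxane (step 4), opened in step 13. The endgame avoids mineral acid because the benzylic carbinol can ionise and the 2,6-dioxygenated benzoic acid can lose CO2.

Key step: step 11

Remark on the chemistry: ring A is numbered C1 (CO2H), C2 (OMe), C3 (side chain), C4/C5 (H), C6 (OAr). Ring B is numbered C1′ (ether O), C2′ (OH), C4′ (CH3), C6′ (CH2OH). The [C@H] centre of the target is read as (R), with priorities OH > aryl > CH2 > H.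

**Step 1**
Reactants: 1 4-hydroxy-2-methoxybenzaldehyde
Product: 2 4-formyl-3-methoxyphenyl N,N-diethylcarbamate
Conditions: ClC(O)NEt2, K2CO3, MeCN, reflux
Reagents that add atoms: N,N-diethylcarbamoyl chloride, CCN(CC)C(=O)Cl
Why: O-carbamoylation of the phenoxide installs both the phenol protection for steps 2–4 and the strong directing group for the later ortho-metalation.

**Step 2**
Reactants: 2 4-formyl-3-methoxyphenyl N,N-diethylcarbamate, 3 3-chloro-2-methylpropene
Product: 7 4-[(1R)-1-hydroxy-3-methylbut-3-en-1-yl]-3-methoxyphenyl N,N-diethylcarbamate, via methallylmagnesium chloride 4 (not isolated), via B-methallyldiisopinocampheylborane 5 (not isolated), via borinate adduct 6 (not isolated)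
Conditions: 3, Mg, THF, 0 °C; (+)-Ipc2BOMe [from (−)-α-pinene, slight excess over 4], Et2O, −78 °C→rt; 2, −78 °C; then aq. NaOH, H2O2, 0 °C→rt
Reagents that add atoms: 3-chloro-2-methylpropene, CC(=C)CCl
Why: In this Brown asymmetric methallylboration the closed chair transition state of the borane from (−)-α-pinene delivers the methallyl group to the Re face of the aryl aldehyde, which sets the (R) carbinol centre.

**Step 3**
Reactants: 7 4-[(1R)-1-hydroxy-3-methylbut-3-en-1-yl]-3-methoxyphenyl N,N-diethylcarbamate
Product: 8 4-[(1R)-1,3-dihydroxy-3-methylbutyl]-3-methoxyphenyl N,N-diethylcarbamate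
Conditions: Co(acac)2 (cat.), PhSiH3, O2 (1 atm), THF, rt
Reagents that add atoms: dioxygen, O=O
Why: In this Mukaiyama hydration, hydrogen-atom transfer to the 1,1-disubstituted alkene gives the tertiary radical, which is trapped by O2 and reduced to the tertiary alcohol without touching the carbinol centre.

**Step 4**
Reactants: 8 4-[(1R)-1,3-dihydroxy-3-methylbutyl]-3-methoxyphenyl N,N-diethylcarbamate
Product: 9 3-methoxy-4-[(4R)-2,2,6,6-tetramethyl-1,3-dioxan-4-yl]phenyl N,N-diethylcarbamate
Conditions: 2-methoxypropene, PPTS (cat.), CH2Cl2, 0 °C→rt; Et3N quench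
Reagents that add atoms: 2-methoxypropene, COC(C)=C
Why: Acid-catalysed acetonide formation with the enol ether removes both O–H groups without breaking a C–O bond at the stereocentre, and the product should form as readily as the twist-boat acetonides of anti-1,3-diols.

**Step 5**
Reactants: 9 3-methoxy-4-[(4R)-2,2,6,6-tetramethyl-1,3-dioxan-4-yl]phenyl N,N-diethylcarbamate
Product: 11 3-methoxy-4-[(4R)-2,2,6,6-tetramethyl-1,3-dioxan-4-yl]-2-(trimethylsilyl)phenyl N,N-diethylcarbamate, via C1 aryllithium 10 (not isolated)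
Conditions: s-BuLi, TMEDA, THF, −78 °C; TMSCl, −78 °C→rt
Reagents that add atoms: chlorotrimethylsilane, C[Si](C)(C)Cl
Why: In this directed ortho-metalation the carbamate and the C2 methoxy group act together on the C1–H between them, and the aryllithium is silylated at −78 °C before anionic ortho-Fries migration can start.

**Step 6**
Reactants: 11 3-methoxy-4-[(4R)-2,2,6,6-tetramethyl-1,3-dioxan-4-yl]-2-(trimethylsilyl)phenyl N,N-diethylcarbamate
Product: 12 3-methoxy-4-[(4R)-2,2,6,6-tetramethyl-1,3-dioxan-4-yl]-2-(trimethylsilyl)phenol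
Conditions: LiAlH4, THF, 0 °C→reflux; Rochelle salt work-up, no acid
Reagents that add atoms: none
Why: Reductive cleavage of the aryl carbamate by hydride expels the phenoxide under non-protic conditions that leave the aryl–silicon bond and the acetonide alone.

**Step 7**
Reactants: 12 3-methoxy-4-[(4R)-2,2,6,6-tetramethyl-1,3-dioxan-4-yl]-2-(trimethylsilyl)phenol
Product: 13 3-methoxy-4-[(4R)-2,2,6,6-tetramethyl-1,3-dioxan-4-yl]-2-(trimethylsilyl)phenyl trifluoromethanesulfonate
Conditions: Tf2O, pyridine, CH2Cl2, −20→0 °C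
Reagents that add atoms: trifluoromethanesulfonic anhydride, O=S(=O)(OS(=O)(=O)C(F)(F)F)C(F)(F)F
Why: O-triflation of the phenol in pyridine-buffered medium completes the ortho-silylaryl triflate (Si on C1, OTf on C6) and is routine in the presence of acetonides.

**Step 8**
Reactants: 14 3-hydroxy-5-methylbenzoic acid
Product: 15 3-(hydroxymethyl)-5-methylphenol
Conditions: BH3·THF, THF, 0 °C→rt; then H2O
Reagents that add atoms: none
Why: Borane reduces the carboxylic acid chemoselectively to the benzylic alcohol, and the phenol is only masked for a time as a borate.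

**Step 9**
Reactants: 15 3-(hydroxymethyl)-5-methylphenol
Product: 16 1-(methoxymethoxy)-3-[(methoxymethoxy)methyl]-5-methylbenzene
Conditions: MOMCl (excess), i-Pr2NEt, CH2Cl2, 0 °C→rt
Reagents that add atoms: chloromethyl methyl ether, COCCl
Why: Exhaustive O-alkylation (MOM ether formation) puts the same group on both hydroxyls, so no selectivity between them is required.

**Step 10**
Reactants: 16 1-(methoxymethoxy)-3-[(methoxymethoxy)methyl]-5-methylbenzene
Product: 19 2-(methoxymethoxy)-6-[(methoxymethoxy)methyl]-4-methylphenol, via ring B aryllithium 17 (not isolated), via dimethyl arylboronate 18 (not isolated)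
Conditions: n-BuLi, Et2O–hexane, 0 °C→rt; B(OMe)3, −78 °C→rt; H2O2, aq. NaOH, 0 °C; NH4Cl to pH 7
Reagents that add atoms: hydrogen peroxide, OO
Why: In this directed ortho-metalation, borylation and oxidative C–B to C–O conversion, the aryl OMOM group and the CH2OMOM arm both bind lithium and converge on the C–H between them, so oxygen enters at C1′ as the only free hydroxyl.

**Step 11**
Reactants: 13 3-methoxy-4-[(4R)-2,2,6,6-tetramethyl-1,3-dioxan-4-yl]-2-(trimethylsilyl)phenyl trifluoromethanesulfonate, 19 2-(methoxymethoxy)-6-[(methoxymethoxy)methyl]-4-methylphenol, 20 carbon dioxide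
Product: 25 2-methoxy-6-{2-(methoxymethoxy)-6-[(methoxymethoxy)methyl]-4-methylphenoxy}-3-[(4R)-2,2,6,6-tetramethyl-1,3-dioxan-4-yl]benzoic acid, via potassium phenoxide 21 (not isolated), via ring A aryne 22 (not isolated), via C1 arylpotassium 23 (not isolated), via potassium carboxylate 24 (not isolated)
Conditions: 19 (2 equiv), KH, THF, 0 °C until H2 ceases; KF (dried), 18-crown-6, CO2 (dried, 1 atm, solution saturated), 0 °C; slow addition of 13 in THF, 0 °C→rt; cold aq. citric acid to pH 4–5
Reagents that add atoms: carbon dioxide, O=C=O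
Why: Proposed new method: fluoride attacks the silicon on C1 of 13 and triflate leaves from C6 to give aryne 22 (C1≡C6), whose C6 terminus is made the more electrophilic one by the inductive pull of the C2 methoxy group and is also the open end next to C5–H, so the hindered phenoxide 21 should bond through oxygen at C6. The charge then sits on C1, flanked by OMe and OAr, as arylpotassium 23, and with no O–H or N–H in the flask it should be taken by dissolved CO2 to give carboxylate 24, so the O–C6 and C1–CO2 bonds form in one operation. The closest known reaction types are the three-component coupling of arynes, amines and CO2 to anthranilic acids under KF/18-crown-6/THF and the fluoride-mediated O-arylation of phenols with silylaryl triflates; the new element is an anionic oxygen nucleophile combined with CO2 capture. No ring closes and no stereocentre is formed, and the (R) centre stays locked in the dioxane. The step needs regioselectivity, which the C2 methoxy group secures, and capture by CO2 ahead of protonation, which is served by preforming the phenoxide with KH, using THF instead of acetonitrile, saturating with CO2 and adding 13 slowly. Binding of CO2 to the 2,6-disubstituted phenoxide is reversible, Kolbe–Schmitt carboxylation and C-arylation of ring B are blocked because both ortho positions and the para position are substituted, and the excess phenoxide should outcompete carboxylate 24 for the aryne.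

**Step 12**
Reactants: 25 2-methoxy-6-{2-(methoxymethoxy)-6-[(methoxymethoxy)methyl]-4-methylphenoxy}-3-[(4R)-2,2,6,6-tetramethyl-1,3-dioxan-4-yl]benzoic acid
Product: 27 6-[2-hydroxy-6-(hydroxymethyl)-4-methylphenoxy]-2-methoxy-3-[(4R)-2,2,6,6-tetramethyl-1,3-dioxan-4-yl]benzoic acid, via silylated bipyridinium salt 26 (not isolated)
Conditions: TMSOTf, 2,2′-bipyridyl (both in excess), MeCN, 0 °C→rt; then H2O, rt
Reagents that add atoms: none
Why: In this silyl triflate/2,2′-bipyridyl MOM cleavage the alkyl MOM ether becomes an N-(alkoxymethyl)bipyridinium salt and the aryl MOM ether a silyl ether, both hydrolysed by water in a nearly neutral medium, so the hot mineral acid that would threaten the carbinol centre and the 2,6-dioxygenated benzoic acid is avoided.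

**Step 13**
Reactants: 27 6-[2-hydroxy-6-(hydroxymethyl)-4-methylphenoxy]-2-methoxy-3-[(4R)-2,2,6,6-tetramethyl-1,3-dioxan-4-yl]benzoic acid
Product: 28 6-[2-hydroxy-6-(hydroxymethyl)-4-methylphenoxy]-3-[(1R)-1,3-dihydroxy-3-methylbutyl]-2-methoxybenzoic acid (target)
Conditions: AcOH–THF–H2O, rt
Reagents that add atoms: none
Why: Mild acid-catalysed ketal hydrolysis cleaves at the acetone carbon of the strained tetramethyl-dioxane, so neither C–O bond of the diol breaks and the (R) configuration should be kept.

**Compound list**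
1 | 4-hydroxy-2-methoxybenzaldehyde | COc1cc(O)ccc1C=O | starting material
2 | 4-formyl-3-methoxyphenyl N,N-diethylcarbamate | CCN(CC)C(=O)Oc1ccc(C=O)c(OC)c1 | intermediate
3 | 3-chloro-2-methylpropene | CC(=C)CCl | starting material
4 | methallylmagnesium chloride | CC(=C)C[Mg]Cl | intermediate
5 | B-methallyldiisopinocampheylborane from (−)-α-pinene | C[C@@H]1[C@@H](B(CC(C)=C)[C@H]3C[C@H]4C[C@@H]([C@@H]3C)C4(C)C)C[C@H]2C[C@@H]1C2(C)C | intermediate
6 | diisopinocampheylborinate of alcohol 7 | C[C@@H]1[C@@H](B(O[C@H](CC(C)=C)c5ccc(OC(=O)N(CC)CC)cc5OC)[C@H]3C[C@H]4C[C@@H]([C@@H]3C)C4(C)C)C[C@H]2C[C@@H]1C2(C)C | intermediate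
7 | 4-[(1R)-1-hydroxy-3-methylbut-3-en-1-yl]-3-methoxyphenyl N,N-diethylcarbamate | CCN(CC)C(=O)Oc1ccc([C@H](O)CC(C)=C)c(OC)c1 | intermediate
8 | 4-[(1R)-1,3-dihydroxy-3-methylbutyl]-3-methoxyphenyl N,N-diethylcarbamate | CCN(CC)C(=O)Oc1ccc([C@H](O)CC(C)(C)O)c(OC)c1 | intermediate
9 | 3-methoxy-4-[(4R)-2,2,6,6-tetramethyl-1,3-dioxan-4-yl]phenyl N,N-diethylcarbamate | CCN(CC)C(=O)Oc1ccc([C@H]2CC(C)(C)OC(C)(C)O2)c(OC)c1 | intermediate
10 | 2-lithio derivative of 9 (Li on ring A C1) | CCN(CC)C(=O)Oc1ccc([C@H]2CC(C)(C)OC(C)(C)O2)c(OC)c1[Li] | intermediate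
11 | 3-methoxy-4-[(4R)-2,2,6,6-tetramethyl-1,3-dioxan-4-yl]-2-(trimethylsilyl)phenyl N,N-diethylcarbamate | CCN(CC)C(=O)Oc1ccc([C@H]2CC(C)(C)OC(C)(C)O2)c(OC)c1[Si](C)(C)C | intermediate
12 | 3-methoxy-4-[(4R)-2,2,6,6-tetramethyl-1,3-dioxan-4-yl]-2-(trimethylsilyl)phenol | COc1c([C@H]2CC(C)(C)OC(C)(C)O2)ccc(O)c1[Si](C)(C)C | intermediate
13 | 3-methoxy-4-[(4R)-2,2,6,6-tetramethyl-1,3-dioxan-4-yl]-2-(trimethylsilyl)phenyl trifluoromethanesulfonate | COc1c([C@H]2CC(C)(C)OC(C)(C)O2)ccc(OS(=O)(=O)C(F)(F)F)c1[Si](C)(C)C | intermediate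
14 | 3-hydroxy-5-methylbenzoic acid | Cc1cc(O)cc(C(=O)O)c1 | starting material
15 | 3-(hydroxymethyl)-5-methylphenol | Cc1cc(O)cc(CO)c1 | intermediate
16 | 1-(methoxymethoxy)-3-[(methoxymethoxy)methyl]-5-methylbenzene | Cc1cc(COCOC)cc(OCOC)c1 | intermediate
17 | 2-lithio derivative of 16 (Li between the two acetal arms) | Cc1cc(COCOC)c([Li])c(OCOC)c1 | intermediate
18 | dimethyl {2-(methoxymethoxy)-6-[(methoxymethoxy)methyl]-4-methylphenyl}boronate | Cc1cc(COCOC)c(B(OC)OC)c(OCOC)c1 | intermediate
19 | 2-(methoxymethoxy)-6-[(methoxymethoxy)methyl]-4-methylphenol | Cc1cc(COCOC)c(O)c(OCOC)c1 | intermediate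
20 | carbon dioxide | O=C=O | starting material
21 | potassium phenoxide of 19 | Cc1cc(COCOC)c([O-])c(OCOC)c1.[K+] | intermediate
22 | ring A aryne, 3-methoxy-4-[(4R)-2,2,6,6-tetramethyl-1,3-dioxan-4-yl]benzyne (C1≡C6) | COC1=C([C@H]2CC(C)(C)OC(C)(C)O2)C=CC#C1 | intermediate
23 | C1 arylpotassium formed by phenoxide addition at C6 | COc1c([C@H]2CC(C)(C)OC(C)(C)O2)ccc(Oc3c(OCOC)cc(C)cc3COCOC)c1[K] | intermediate
24 | potassium salt of acid 25 | COc1c([C@H]2CC(C)(C)OC(C)(C)O2)ccc(Oc3c(OCOC)cc(C)cc3COCOC)c1C(=O)[O-].[K+] | intermediate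
25 | 2-methoxy-6-{2-(methoxymethoxy)-6-[(methoxymethoxy)methyl]-4-methylphenoxy}-3-[(4R)-2,2,6,6-tetramethyl-1,3-dioxan-4-yl]benzoic acid | COc1c([C@H]2CC(C)(C)OC(C)(C)O2)ccc(Oc3c(OCOC)cc(C)cc3COCOC)c1C(=O)O | intermediate
26 | TMS ester, aryl TMS ether, N-(benzyloxymethyl)-2,2′-bipyridinium triflate derived from 25 | COc1c([C@H]2CC(C)(C)OC(C)(C)O2)ccc(Oc3c(O[Si](C)(C)C)cc(C)cc3COC[n+]4ccccc4-c5ccccn5)c1C(=O)O[Si](C)(C)C.[O-]S(=O)(=O)C(F)(F)F | intermediate
27 | 6-[2-hydroxy-6-(hydroxymethyl)-4-methylphenoxy]-2-methoxy-3-[(4R)-2,2,6,6-tetramethyl-1,3-dioxan-4-yl]benzoic acid | COc1c([C@H]2CC(C)(C)OC(C)(C)O2)ccc(Oc3c(O)cc(C)cc3CO)c1C(=O)O | intermediate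
28 | 6-[2-hydroxy-6-(hydroxymethyl)-4-methylphenoxy]-3-[(1R)-1,3-dihydroxy-3-methylbutyl]-2-methoxybenzoic acid | COc1c([C@H](O)CC(C)(C)O)ccc(Oc2c(O)cc(C)cc2CO)c1C(=O)O | target

**Total step count:** 13. **Longest linear sequence:** 10 (steps 1–7, 11, 12, 13).

**Steps most likely to fail**

1. **Step 11.** Protonation of the C1 aryl anion may outrun carboxylation; the proton could come from traces of water, the medium, or the ring B benzylic CH2 by internal transfer. The phenoxide may also be tied up as its carbonate, which could add to the aryne with acyl transfer, and the product carboxylate may be arylated further.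
 - The fallback sets out from 13 and 19 and makes the two bonds in two known operations.
 - Fluoride-mediated O-arylation of the free phenol 19 with 13 (CsF, MeCN, rt), where proton capture is now wanted, gives the C1–H diaryl ether F1 with the same methoxy-controlled regiochemistry.
 - Directed ortho-lithiation of the C1–H between OMe and OAr (n-BuLi, THF, −78→0 °C) gives the C1 aryllithium F2.
 - Quenching F2 with CO2 and acidifying with citric acid comes back to the route at 25.

2. **Step 12.** Cleavage of the alkyl MOM ether may be incomplete, or the silyl triflate may open the dioxane at its benzylic C–O bond with erosion of configuration.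
 - The fallback changes the ring B protecting-group plan and sets out from 15.
 - Ethyl vinyl ether with catalytic PPTS gives the bis(1-ethoxyethyl) ether F3.
 - The lithiation, borylation and oxidation of step 10 turn F3 into the free central phenol F4.
 - Coupling of F4 with 13 and 20 as in step 11 gives the acid F5.
 - A single treatment with AcOH–THF–H2O at rt removes both ethoxyethyl acetals and the acetonide, and the fallback comes back to the route at 28.

3. **Step 5.** Deprotonation may occur at C5 or at the benzylic dioxane C–H instead of the crowded C1, or the carbamoyl group may migrate before silylation.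
 - The fallback moves the silylation to the aldehyde stage and sets out from 2.
 - Lithium 4-methylpiperazin-1-ide adds to the aldehyde in THF at low temperature to give the lithium α-amino alkoxide F6, which is protected in situ and cannot be deprotonated at the benzylic carbon.
 - s-BuLi/TMEDA at −78 °C, then TMSCl and aqueous work-up, give the silylated aldehyde F7.
 - F7 goes through the operations of steps 2 to 4 by way of the silylated homoallylic alcohol F8 and the silylated diol F9, and the fallback comes back to the route at 11.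

**Further compounds**
F1 | step 11 | (4R)-4-{2-methoxy-4-[2-(methoxymethoxy)-6-(methoxymethoxymethyl)-4-methylphenoxy]phenyl}-2,2,6,6-tetramethyl-1,3-dioxane | COc1c([C@H]2CC(C)(C)OC(C)(C)O2)ccc(Oc3c(OCOC)cc(C)cc3COCOC)c1
F2 | step 11 | C1 aryllithium of F1 | COc1c([C@H]2CC(C)(C)OC(C)(C)O2)ccc(Oc3c(OCOC)cc(C)cc3COCOC)c1[Li]
F3 | step 12 | 1-(1-ethoxyethoxy)-3-[(1-ethoxyethoxy)methyl]-5-methylbenzene (mixture of acetal epimers) | Cc1cc(COC(C)OCC)cc(OC(C)OCC)c1
F4 | step 12 | 2-(1-ethoxyethoxy)-6-[(1-ethoxyethoxy)methyl]-4-methylphenol (mixture of acetal epimers) | Cc1cc(COC(C)OCC)c(O)c(OC(C)OCC)c1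
F5 | step 12 | 6-{2-(1-ethoxyethoxy)-6-[(1-ethoxyethoxy)methyl]-4-methylphenoxy}-2-methoxy-3-[(4R)-2,2,6,6-tetramethyl-1,3-dioxan-4-yl]benzoic acid (mixture of acetal epimers) | COc1c([C@H]2CC(C)(C)OC(C)(C)O2)ccc(Oc3c(OC(C)OCC)cc(C)cc3COC(C)OCC)c1C(=O)O
F6 | step 5 | lithium α-(4-methylpiperazin-1-yl) alkoxide of aldehyde 2 | CCN(CC)C(=O)Oc1ccc(C([O-])N2CCN(C)CC2)c(OC)c1.[Li+]
F7 | step 5 | 4-formyl-3-methoxy-2-(trimethylsilyl)phenyl N,N-diethylcarbamate | CCN(CC)C(=O)Oc1ccc(C=O)c(OC)c1[Si](C)(C)C
F8 | step 5 | 4-[(1R)-1-hydroxy-3-methylbut-3-en-1-yl]-3-methoxy-2-(trimethylsilyl)phenyl N,N-diethylcarbamate | CCN(CC)C(=O)Oc1ccc([C@H](O)CC(C)=C)c(OC)c1[Si](C)(C)C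
F9 | step 5 | 4-[(1R)-1,3-dihydroxy-3-methylbutyl]-3-methoxy-2-(trimethylsilyl)phenyl N,N-diethylcarbamate | CCN(CC)C(=O)Oc1ccc([C@H](O)CC(C)(C)O)c(OC)c1[Si](C)(C)C
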